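At late times both earlier flasks stand still with electrophile left over, so the late rows are the ones to read.

| setting | summer | dusk | blue | grey |
|---|---|---|---|---|
| electrophile | 20 mM | 20 mM | 20 mM | 20 mM |
| nucleophile | 0.95 equiv (fed, over 3.0 min) | 0.95 equiv (fed, over 3.0 min) | 0.950 equiv (fed, over 3.0 min) | 0.950 equiv (fed, over 3.0 min) |
| free base | 2.3 equiv | 3.5 equiv | 2.00 equiv | 2.60 equiv |
| protic impurity | 10 mM | 10 mM | 10.0 mM | 10.0 mM |
| remark | run made earlier | run made earlier |  |  |
| time |  |  | 12 h | 12 h |

- summer (time / h: electrophile / %, target / %): 0.500: 42.5, 58.9; 1.00: 33.9, 64.7; 2.50: 27.7, 71.6; 6.00: 28.9, 71.0
- dusk (time / h: electrophile / %, target / %): 1.50: 30.0, 71.5; 3.00: 28.5, 71.2; 5.00: 27.1, 69.8; 6.00: 30.8, 69.8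

(each reading ± 1 percentage point)

- the earlier runs were read with a standard deviation of 1 percentage point
- on the list of suspects stand: electrophile + nucleophile -> acid set free + target; nucleophile + acid set free <-> protonated nucleophile; acid set free + free base <-> salt of the base; nucleophile + protic impurity -> quenched reagent; acid set free + target -> side product

* part of the electrophile that has reacted at the end, blue
* part of the electrophile that has reacted at the end, grey
* what raising the equivalents of free base from its lowest to its highest value here does to the part of the electrophile that has reacted (changes below 5 percentage points count as none) (it rises / it falls / no change)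

Summer's rows from 2.50 h on and dusk's rows from 1.50 h on lie flat, and these six target readings average 70.8%. Summer's two average 71.3% and dusk's four 70.6%, a gap of 0.70 percentage points against a scatter of 1 point, although the free base goes from 2.3 equiv to 3.5 equiv.

So I look at the nucleophile. Of 19.0 mM fed, 14.2 mM became target, and I suppose the other 4.84 mM became quenched reagent. I replace each falling curve by its mean: c(electrophile) 12.9 mM, c(protic impurity) 7.58 mM. This gives the selectivity factor, the number of times more readily the nucleophile takes the electrophile than the impurity at equal concentrations: S = 1.72. Integrating instead of averaging gives 1.86, somewhat more than the mean form, and that gap is the error I accept.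

S contains no free base, and blue's 40.0 mM of it is more than the 14.2 mM of acid released along with that target. I therefore commit to 70.8% for blue and for grey.

The forecast gives 70.5% for blue, 71% for grey and no change, holding that “acid capture is already complete”.

The flask gives 71.6% for blue, 71.6% for grey, and no change, a change of 0 points. At the end of blue the nucleophile, the limiting reagent, stands at 0% of its charge and the free base at 64.8%. With blue's own means, S estimates that 74.2% of the nucleophile goes to the electrophile.

    electrophile + nucleophile → acid set free + target (k = 3.60 L mol⁻¹ min⁻¹)
    nucleophile + acid set free ⇌ protonated nucleophile, settled at all times (K = 7000 L mol⁻¹)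
    acid set free + free base ⇌ salt of the base, settled at all times (K = 83000 L mol⁻¹)
    nucleophile + protic impurity → quenched reagent (k = 1.80 L mol⁻¹ min⁻¹)
    acid set free + target → side product (k = 3.40 L mol⁻¹ min⁻¹)

Take a neighbour flask, blue's recipe with 5.0 mM of electrophile and the same concentration of protic impurity. Starting from the charges and passing once through the means, S estimates the nucleophile's share going to the electrophile at 46.2%, then 43.5%, so I expect 41.3% of the electrophile to react. The computed flask gives 44.3%.

The earlier runs and the new flask are calculated on assumed constants; scatter was added.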